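The route rests on cutting the cyclopentane (ring C) at two bonds: the C–C bond between the ring-fusion CH and the quaternary C(CH3)(CH2Ar) carbon, and the C–O bond of the tertiary aryl ether carbon. These two carbons sit 1,3-cis on ring C, which is fused to the carane six-membered ring (ring D). One Lewis-acid-triggered operation, a conrotatory 4π closure of a cross-conjugated dienone whose oxyallyl cation is trapped by the tethered phenol oxygen, closes ring C and the seven-membered ether ring B and sets three stereocentres. Its precursor is a carvone-derived carenyl (E)-alkenyl ketone that carries this phenol as a triethylsilyl ether.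

Key step: step 14

Remarks on the chemistry (assumptions and conventions)
- The bicyclic carane intermediates are named with bicyclo[4.1.0]heptane (carane) numbering.
- For the dienone and all pentacycles the following locants are used: C-1 benzylic carbon on ring A (arene); C-2 carbon bearing CH3 and C-1; C-3 the CH between C-2 and the cyclopropane; C-4 and C-6 cyclopropane CH (C-4 bonded to C-3); C-5 C(CH3)2; C-7 CH2; C-8 CH(CH3); C-9 the carbon bonded to C-3, C-8 and C-10 (the tertiary aryl ether carbon of the pentacycles); C-10 the ketone carbon of the dienone and of the cyclisation product; C-11 the carbon between C-10 and C-2.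
- Rings: B = seven-membered ether ring (O, C-9, C-3, C-2, C-1 and two ring-A carbons); C = cyclopentane C-2, C-3, C-9, C-10, C-11; D = cyclohexane C-3, C-4, C-6, C-7, C-8, C-9; E = cyclopropane C-4, C-5, C-6.
- "Configuration as in the target" means: on ring C the ether oxygen on C-9, H-3 and C-1 share one face, while the CH3 on C-2 and ring D lie on the other; the cyclopropane is anti to C-2 across C-3–C-4; the C-8 methyl is cis to the cyclopropane; the C-1 substituent, once present, lies on the face of ring B away from the C-10–C-11 bridge.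
- 3,5-Bis(benzyloxy)phenol is taken as a commercial starting material.
- The phenol is deliberately carried into the cyclisation as a silyl ether: a free phenol sits 5-exo to the enone carbon C-2 and would add there (and release protic acid beside the cyclopropane) before the electrocyclisation.
- Stereocentres that are erased within the next steps (the carbinol at C-10, the methyl ether at C-1) are left undefined in the SMILES; either epimer serves.

Step 1
Reactants: 1 (S)-(+)-carvone
Product: 2 (5S)-5-(2-bromopropan-2-yl)-2-methylcyclohex-2-en-1-one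
Conditions: HBr (33% in AcOH), 0 °C
Reagents that add atoms: hydrogen bromide, Br
Why: Markovnikov hydrobromination of the electron-rich isopropenyl alkene gives the tertiary bromide and leaves the conjugated alkene and the C-5 stereocentre untouched.

Step 2
Reactants: 2 (5S)-5-(2-bromopropan-2-yl)-2-methylcyclohex-2-en-1-one
Product: 3 (1R,6S)-3,7,7-trimethylbicyclo[4.1.0]hept-3-en-2-one
Conditions: KOH, MeOH, 0 °C
Reagents that add atoms: none
Why: The α′-enolate displaces the tertiary bromide in a 3-exo-tet intramolecular alkylation (1,3-elimination), so the isopropenyl carbon becomes the CMe2 of a cyclopropane that can only be cis-fused, its second stereocentre following from C-5 of carvone; low temperature avoids the base-induced ring expansion.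

Step 3
Reactants: 3 (1R,6S)-3,7,7-trimethylbicyclo[4.1.0]hept-3-en-2-one
Product: 4 (1R,3S,4S,6S)-3,4-epoxy-3,7,7-trimethylbicyclo[4.1.0]heptan-2-one (epoxide anti to the cyclopropane)
Conditions: 30% H2O2, NaOH (cat.), MeOH, 0 °C
Reagents that add atoms: hydrogen peroxide, OO
Why: Weitz–Scheffer nucleophilic epoxidation of the α-methyl enone, hydroperoxide adding to the face anti to the gem-dimethylcyclopropane (a configuration that is erased later).

Step 4
Reactants: 4 (1R,3S,4S,6S)-3,4-epoxy-3,7,7-trimethylbicyclo[4.1.0]heptan-2-one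
Product: 6 (1R,4S,6S)-3,7,7-trimethylbicyclo[4.1.0]hept-2-en-4-ol, via epoxy hydrazone 5 (not isolated)
Conditions: N2H4·H2O, AcOH (cat.), MeOH, 0 °C → rt
Reagents that add atoms: none
Why: Wharton transposition, in which the epoxy hydrazone opens to a vinyl diazene that loses N2, moving oxygen from C-2 to C-4 and the alkene to C-2=C-3; the carbinol configuration is retained from the epoxide and is irrelevant because it is oxidised next.

Step 5
Reactants: 6 (1R,4S,6S)-3,7,7-trimethylbicyclo[4.1.0]hept-2-en-4-ol
Product: 7 (1R,6S)-3,7,7-trimethylbicyclo[4.1.0]hept-2-en-4-one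
Conditions: MnO2, CH2Cl2, rt
Reagents that add atoms: none
Why: Selective allylic alcohol oxidation under neutral conditions that leave the vinylcyclopropane alone.

Step 6
Reactants: 7 (1R,6S)-3,7,7-trimethylbicyclo[4.1.0]hept-2-en-4-one
Product: 9 (1R,3S,6S)-3,7,7-trimethylbicyclo[4.1.0]heptan-4-one (3-CH3 cis to the cyclopropane), via lithium enolate 8 (not isolated)
Conditions: LiBH(s-Bu)3, THF, −78 °C; aq. NH4Cl
Reagents that add atoms: none
Why: Conjugate hydride addition of the bulky borohydride to the carvone-type α-methyl enone, without radical intermediates that could open the cyclopropane; protonation of the enolate at C-3 anti to the cyclopropane places CH3 cis to it, which is also the thermodynamically preferred epimer of 4-caranones.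

Step 7
Reactants: 9 (1R,3S,6S)-3,7,7-trimethylbicyclo[4.1.0]heptan-4-one
Product: 11 (1R,3S,6R)-3,7,7-trimethylbicyclo[4.1.0]hept-4-en-4-yl trifluoromethanesulfonate, via lithium enolate 10 (not isolated)
Conditions: LDA, THF, −78 °C; PhNTf2, −78 → 0 °C
Reagents that add atoms: N-phenylbis(trifluoromethanesulfonimide), O=S(=O)(N(c1ccccc1)S(=O)(=O)C(F)(F)F)C(F)(F)F
Why: Kinetic deprotonation at the less substituted α-carbon C-5 and O-sulfonylation of the enolate give the C-4=C-5 enol triflate regioselectively and leave the C-3 stereocentre untouched.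

Step 8
Reactants: 11 (1R,3S,6R)-3,7,7-trimethylbicyclo[4.1.0]hept-4-en-4-yl trifluoromethanesulfonate
Product: 12 (1R,3S,6S)-N-methoxy-N,3,7,7-tetramethylbicyclo[4.1.0]hept-4-ene-4-carboxamide
Conditions: Pd(OAc)2 (cat.), Xantphos (cat.), CO (1 atm), MeNHOMe·HCl, Et3N, DMF, 60 °C
Reagents that add atoms: carbon monoxide, [C-]#[O+]; N,O-dimethylhydroxylamine hydrochloride, CNOC.Cl
Why: Palladium-catalysed aminocarbonylation of a vinyl triflate (oxidative addition to zerovalent palladium, CO insertion, capture of the acylpalladium by the hydroxylamine) gives the unsaturated Weinreb amide with the carbon that becomes C-10.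

Step 9
Reactants: 13 propargyl alcohol
Product: 15 (2E)-3-iodo-2-methylprop-2-en-1-ol, via alkenylalane 14 (not isolated)
Conditions: Me3Al, Cp2ZrCl2 (cat.), CH2Cl2, 0 °C → rt; I2, THF, −30 °C; aq. HCl
Reagents that add atoms: trimethylaluminium (Me3Al), C[Al](C)C; iodine, II
Why: Zirconium-catalysed carboalumination (syn addition of CH3–Al across the alkyne, aluminium at the terminal carbon) followed by iodinolysis with retention fixes the trisubstituted (E)-alkene with iodine trans to CH2OH.

Step 10
Reactants: 15 (2E)-3-iodo-2-methylprop-2-en-1-ol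
Product: 16 (1E)-3-bromo-1-iodo-2-methylprop-1-ene
Conditions: CBr4, PPh3, CH2Cl2, 0 °C
Reagents that add atoms: tetrabromomethane, BrC(Br)(Br)Br
Why: Appel bromination of the primary allylic alcohol under neutral conditions, without allylic transposition or loss of alkene geometry.

Step 11
Reactants: 17 3,5-bis(benzyloxy)phenol; 16 (1E)-3-bromo-1-iodo-2-methylprop-1-ene
Product: 19 3,5-bis(benzyloxy)-2-[(2E)-3-iodo-2-methylprop-2-en-1-yl]phenol, via sodium phenoxide 18 (not isolated)
Conditions: NaH, toluene, 0 °C → rt; then 16, rt
Reagents that add atoms: none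
Why: ortho-C-Allylation of a metal phenoxide in a non-polar solvent, where the tight sodium ion pair directs SN2 attack of the ring carbon next to oxygen on the primary allylic bromide; this places the one free phenol ortho to the new side chain and keeps the (E)-iodoalkene.

Step 12
Reactants: 19 3,5-bis(benzyloxy)-2-[(2E)-3-iodo-2-methylprop-2-en-1-yl]phenol
Product: 20 [3,5-bis(benzyloxy)-2-[(2E)-3-iodo-2-methylprop-2-en-1-yl]phenoxy]triethylsilane
Conditions: Et3SiCl, imidazole, CH2Cl2, 0 °C → rt
Reagents that add atoms: chlorotriethylsilane, CC[Si](Cl)(CC)CC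
Why: Standard O-silylation; the triethylsilyl ether blocks conjugate addition of the phenol to the future enone and is the latent oxygen nucleophile of step 14.

Step 13
Reactants: 20 [3,5-bis(benzyloxy)-2-[(2E)-3-iodo-2-methylprop-2-en-1-yl]phenoxy]triethylsilane; 12 (1R,3S,6S)-N-methoxy-N,3,7,7-tetramethylbicyclo[4.1.0]hept-4-ene-4-carboxamide
Product: 22 (2E)-4-[2,4-bis(benzyloxy)-6-(triethylsilyloxy)phenyl]-3-methyl-1-[(1R,3S,6S)-3,7,7-trimethylbicyclo[4.1.0]hept-4-en-4-yl]but-2-en-1-one, via vinyllithium 21 (not isolated)
Conditions: t-BuLi (2 equiv), Et2O, −78 °C; then 12, THF, −78 → −20 °C; aq. NH4Cl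
Reagents that add atoms: none
Why: Iodine–lithium exchange with retention of alkene geometry gives the vinyllithium, whose addition to the Weinreb amide stops at the chelated tetrahedral adduct and releases the cross-conjugated (E)-dienone on work-up (Weinreb ketone synthesis).

Step 14
Reactants: 22 (2E)-4-[2,4-bis(benzyloxy)-6-(triethylsilyloxy)phenyl]-3-methyl-1-[(1R,3S,6S)-3,7,7-trimethylbicyclo[4.1.0]hept-4-en-4-yl]but-2-en-1-one
Product: 24 pentacyclic C-10 ketone (rings B and C closed; benzylic C-1 is CH2; two benzyl ethers on ring A; configuration as in the target), via difluoroboron enolate 23 (not isolated)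
Conditions: BF3·OEt2, 2,6-di-tert-butyl-4-methylpyridine (cat.), CH2Cl2, −78 → −20 °C; aq. NaHCO3
Reagents that add atoms: none
Why: Proposed new method: BF3 on the C-10 carbonyl gives the 3-oxidopentadienyl cation, which closes by thermal conrotatory 4π electrocyclisation (ring C, new C-2–C-3 bond), and the resulting oxyallyl cation is captured at its fully substituted terminus C-9 by the silyl ether oxygen in a 7-exo closure (ring B), fluoride transfer from boron removing the silyl group as Et3SiF and leaving boron enolate 23, which aqueous work-up protonates to ketone 24. The closest known reaction type is the interrupted Nazarov cyclisation in which a tethered arene, alkene or silyl-terminated nucleophile traps the oxyallyl cation; an aryl silyl ether oxygen as the trap, the bridging seven-membered closure, the quaternary terminus and the vinylcyclopropane terminus go beyond that precedent. C-2 and C-3: conrotation of the (E)-alkene (C-1 outside, CH3 inside) against the ring-fixed cyclohexene terminus (C-4 outside, H inside) places C-1 cis to H-3 and CH3 cis to C-4, and their absolute sense follows from torquoselectivity, the new bond forming on the face of C-3 anti to the cyclopropane, whose endo methyl and the cis C-8 methyl shield the other face. C-9: the four-atom tether from C-2 can deliver oxygen only to the face of ring C that carries C-1, which fixes the cis ring fusion. The step needs capture at C-9 and not at C-11 (which would close a six-membered ring), and it needs the cyclopropane to survive; the first rests on the larger positive charge at the fully substituted terminus, the second on the masked phenol (no conjugate addition to C-2, no protic acid), the absence of a nucleophilic counter-ion and the low temperature.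

Step 15
Reactants: 24 pentacyclic C-10 ketone
Product: 25 C-10 alcohol of 24 (carbinol configuration not defined)
Conditions: NaBH4, MeOH/THF, 0 °C → rt
Reagents that add atoms: none
Why: Hydride reduction of the ring-C ketone; the carbinol configuration is immaterial because C-10 becomes CH2 two steps later.

Step 16
Reactants: 25 C-10 alcohol of 24
Product: 27 S-methyl xanthate of 25, via sodium xanthate 26 (not isolated)
Conditions: NaH, imidazole (cat.), THF, 0 °C; CS2; MeI, rt
Reagents that add atoms: carbon disulfide, S=C=S; iodomethane, CI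
Why: Xanthate formation (alkoxide addition to CS2, then S-methylation of the xanthate salt), the first half of a Barton–McCombie deoxygenation, which tolerates the hindered secondary alcohol.

Step 17
Reactants: 27 S-methyl xanthate of 25
Product: 28 pentacycle with C-10 as CH2 (C-1 still CH2; two benzyl ethers; configuration as in the target)
Conditions: Bu3SnH, AIBN (cat.), toluene, 100 °C
Reagents that add atoms: none
Why: Barton–McCombie radical deoxygenation, the secondary C-10 radical being reduced by the stannane faster than it could expel the β-aryloxy group; no stereocentre is formed.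

Step 18
Reactants: 28 pentacycle with C-10 as CH2
Product: 29 C-1 methyl ether of 28 (C-1 configuration not defined)
Conditions: DDQ, CH2Cl2/MeOH, 0 °C → rt
Reagents that add atoms: methanol, CO
Why: DDQ abstracts hydride from the only C–H that is benzylic to the trioxygenated ring; the resulting quinone-methide-type cation cannot eliminate (C-2 is quaternary) and is captured by methanol (oxidative benzylic etherification), the C-1 configuration being immaterial.

Step 19
Reactants: 29 C-1 methyl ether of 28
Product: 30 C-1 (2-methylallyl) pentacycle (two benzyl ethers; C-1 configuration as in the target)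
Conditions: CH2=C(CH3)CH2SiMe3, TMSOTf (cat.), CH2Cl2, −78 → −40 °C
Reagents that add atoms: trimethyl(2-methylallyl)silane, CC(=C)C[Si](C)(C)C
Why: Hosomi–Sakurai substitution through the same benzylic cation, in which the allylsilane should add to C-1 anti to the C-2–C-11 bond, on the face of ring B away from the C-10–C-11 bridge and ring D over which only H-3 projects, which is the target configuration at C-1.

Step 20
Reactants: 30 C-1 (2-methylallyl) pentacycle
Product: 31 C-1 isobutyl pentacycle with both ring-A hydroxyls free
Conditions: H2 (1 atm), Pd/C, EtOAc/EtOH, rt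
Reagents that add atoms: none
Why: Heterogeneous hydrogenation saturates the 1,1-disubstituted alkene to the isobutyl group and hydrogenolyses both benzyl ethers, leaving the unactivated cyclopropane and the tertiary alkyl aryl ether.

Step 21
Reactants: 31 C-1 isobutyl pentacycle with both ring-A hydroxyls free
Product: 32 CNP0202714.1 (target)
Conditions: Cl2CHOMe, TiCl4, CH2Cl2, −78 → 0 °C; ice-cold aq. HCl
Reagents that add atoms: dichloromethyl methyl ether, COC(Cl)Cl; water, O
Why: Twofold Rieche formylation (electrophilic aromatic substitution by the TiCl4-activated dichloromethyl ether, then hydrolysis) at the only two free ring-A positions, each ortho to a hydroxyl that directs through its titanium phenoxide.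

Compound list
1 | (S)-(+)-carvone | CC1=CC[C@H](C(C)=C)CC1=O | starting material
2 | (5S)-5-(2-bromopropan-2-yl)-2-methylcyclohex-2-en-1-one | CC1=CC[C@H](C(C)(C)Br)CC1=O | intermediate
3 | (1R,6S)-3,7,7-trimethylbicyclo[4.1.0]hept-3-en-2-one | CC1=CC[C@@H]2C(C)(C)[C@@H]2C1=O | intermediate
4 | (1R,3S,4S,6S)-3,4-epoxy-3,7,7-trimethylbicyclo[4.1.0]heptan-2-one | C[C@]12O[C@H]1C[C@@H]1C(C)(C)[C@@H]1C2=O | intermediate
5 | hydrazone of 4 (not isolated) | C[C@]12O[C@H]1C[C@@H]1C(C)(C)[C@@H]1C2=NN | intermediate
6 | (1R,4S,6S)-3,7,7-trimethylbicyclo[4.1.0]hept-2-en-4-ol | CC1=C[C@H]2C(C)(C)[C@H]2C[C@@H]1O | intermediate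
7 | (1R,6S)-3,7,7-trimethylbicyclo[4.1.0]hept-2-en-4-one | CC1=C[C@H]2C(C)(C)[C@H]2CC1=O | intermediate
8 | lithium C-3 enolate of 9 (not isolated) | [Li+].[O-]C1=C(C)C[C@@H]2[C@H](C1)C2(C)C | intermediate
9 | (1R,3S,6S)-3,7,7-trimethylbicyclo[4.1.0]heptan-4-one | O=C1C[C@H]2[C@@H](C[C@@H]1C)C2(C)C | intermediate
10 | lithium C-5 enolate of 9 (not isolated) | [Li+].[O-]C1=C[C@H]2[C@@H](C[C@@H]1C)C2(C)C | intermediate
11 | (1R,3S,6R)-3,7,7-trimethylbicyclo[4.1.0]hept-4-en-4-yl trifluoromethanesulfonate | O=S(=O)(OC1=C[C@H]2[C@@H](C[C@@H]1C)C2(C)C)C(F)(F)F | intermediate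
12 | (1R,3S,6S)-N-methoxy-N,3,7,7-tetramethylbicyclo[4.1.0]hept-4-ene-4-carboxamide | CON(C)C(=O)C1=C[C@H]2[C@@H](C[C@@H]1C)C2(C)C | intermediate
13 | propargyl alcohol | C#CCO | starting material
14 | (E)-alkenylalane, dimethylaluminium alkoxide (not isolated) | C[Al](C)OC/C(C)=C/[Al](C)C | intermediate
15 | (2E)-3-iodo-2-methylprop-2-en-1-ol | OC/C(C)=C/I | intermediate
16 | (1E)-3-bromo-1-iodo-2-methylprop-1-ene | BrC/C(C)=C/I | intermediate
17 | 3,5-bis(benzyloxy)phenol | Oc1cc(OCc2ccccc2)cc(OCc2ccccc2)c1 | starting material
18 | sodium 3,5-bis(benzyloxy)phenoxide (not isolated) | [Na+].[O-]c1cc(OCc2ccccc2)cc(OCc2ccccc2)c1 | intermediate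
19 | 3,5-bis(benzyloxy)-2-[(2E)-3-iodo-2-methylprop-2-en-1-yl]phenol | Oc1cc(OCc2ccccc2)cc(OCc2ccccc2)c1C/C(C)=C/I | intermediate
20 | triethylsilyl ether of 19 | CC[Si](CC)(CC)Oc1cc(OCc2ccccc2)cc(OCc2ccccc2)c1C/C(C)=C/I | intermediate
21 | (E)-vinyllithium from 20 (not isolated) | CC[Si](CC)(CC)Oc1cc(OCc2ccccc2)cc(OCc2ccccc2)c1C/C(C)=C/[Li] | intermediate
22 | carenyl (E)-alkenyl ketone, phenol as triethylsilyl ether (cyclisation precursor) | CC[Si](CC)(CC)Oc1cc(OCc2ccccc2)cc(OCc2ccccc2)c1C/C(C)=C/C(=O)C1=C[C@H]2[C@@H](C[C@@H]1C)C2(C)C | intermediate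
23 | difluoroboron enolate of 24 (not isolated) | C1c2c(OCc4ccccc4)cc(OCc4ccccc4)cc2O[C@]23C(OB(F)F)=C[C@@]1(C)[C@H]2[C@H]1[C@@H](C[C@@H]3C)C1(C)C | intermediate
24 | pentacyclic α-aryloxy cyclopentanone (C-10 ketone, benzylic CH2) | C1c2c(OCc4ccccc4)cc(OCc4ccccc4)cc2O[C@]23C(=O)C[C@@]1(C)[C@H]2[C@H]1[C@@H](C[C@@H]3C)C1(C)C | intermediate
25 | C-10 alcohol (carbinol centre undefined) | C1c2c(OCc4ccccc4)cc(OCc4ccccc4)cc2O[C@]23C(O)C[C@@]1(C)[C@H]2[C@H]1[C@@H](C[C@@H]3C)C1(C)C | intermediate
26 | sodium xanthate of 25 (not isolated) | C1c2c(OCc4ccccc4)cc(OCc4ccccc4)cc2O[C@]23C(OC(=S)[S-])C[C@@]1(C)[C@H]2[C@H]1[C@@H](C[C@@H]3C)C1(C)C.[Na+] | intermediate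
27 | S-methyl xanthate of 25 | C1c2c(OCc4ccccc4)cc(OCc4ccccc4)cc2O[C@]23C(OC(=S)SC)C[C@@]1(C)[C@H]2[C@H]1[C@@H](C[C@@H]3C)C1(C)C | intermediate
28 | deoxygenated pentacycle (C-10 and C-1 both CH2) | C1c2c(OCc4ccccc4)cc(OCc4ccccc4)cc2O[C@]23CC[C@@]1(C)[C@H]2[C@H]1[C@@H](C[C@@H]3C)C1(C)C | intermediate
29 | C-1 methyl ether (C-1 undefined) | COC1c2c(OCc4ccccc4)cc(OCc4ccccc4)cc2O[C@]23CC[C@@]1(C)[C@H]2[C@H]1[C@@H](C[C@@H]3C)C1(C)C | intermediate
30 | C-1 (2-methylallyl) pentacycle, dibenzyl ether | C=C(C)C[C@H]1c2c(OCc4ccccc4)cc(OCc4ccccc4)cc2O[C@]23CC[C@@]1(C)[C@H]2[C@H]1[C@@H](C[C@@H]3C)C1(C)C | intermediate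
31 | C-1 isobutyl pentacycle, free bis-phenol | CC(C)C[C@H]1c2c(O)cc(O)cc2O[C@]23CC[C@@]1(C)[C@H]2[C@H]1[C@@H](C[C@@H]3C)C1(C)C | intermediate
32 | CNP0202714.1 | CC(C)C[C@H]1c2c(O)c(C=O)c(O)c(C=O)c2O[C@]23CC[C@@]1(C)[C@H]2[C@H]1[C@@H](C[C@@H]3C)C1(C)C | target

Total step count: 21.
Longest linear sequence: 17 steps (steps 1–8, then 13–21).

Steps most likely to fail

1. Step 14.
What may go wrong: the hindered silyl ether oxygen may reach C-9 too slowly, so that the oxyallyl cation is lost to proton loss or to a 1,2-hydride shift from C-3 that puts the charge next to the cyclopropane and opens it. Oxygen may instead close onto C-11 in a six-membered ring. Acid-induced scrambling of the alkene geometry before closure would divert material.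
Fallback (known reactions only), setting out from 22 and returning at 24: C–C and C–O bond formation are separated. A reductive Nazarov cyclisation (BF3·OEt2 with excess Et3SiH, CH2Cl2, −78 → 0 °C), in which hydride traps the oxyallyl cation, would give the silyl-protected cyclopentanone with hydrogen on C-9, F1, with C-2 and C-3 set as in the main route. Thermodynamic enol silylation (Me3SiCl, NaI, Et3N, MeCN) toward the more substituted side would give the C-9=C-10 trimethylsilyl enol ether F2, and NBS (THF, −78 °C) the tertiary α-bromo ketone F3. Fluoride (Bu4NF, THF, 0 °C) would then free the phenoxide, which displaces the tertiary α-keto bromide at C-9 from the only face its tether reaches, giving 24.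

2. Step 19.
What may go wrong: poor or reversed facial selectivity in the addition to the C-1 cation, or slow capture at this neopentyl centre so that the cation is consumed in other ways.
Fallback, setting out from 28 and returning at 31: the order of the two bonds to C-1 is inverted, so that hydride and not carbon enters last. Excess DDQ in wet CH2Cl2 would give the C-1 aryl ketone F4. The isobutylcerium reagent (i-BuLi, CeCl3, THF, −78 °C) would add to this non-enolisable ketone to give the tertiary benzylic alcohol F5. Ionic hydrogenation (Et3SiH, CF3CO2H, CH2Cl2, −40 °C) would deliver hydride to the face that the carbon nucleophile preferred and so give the C-1 isobutyl dibenzyl ether F6 with the target configuration; hydrogenolysis under the conditions of step 20 would give 31.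

3. Step 21.
What may go wrong: TiCl4 and the HCl released may open the cyclopropane or ionise the tertiary C-9–O bond, and the second formylation may stall once the first aldehyde deactivates the ring.
Fallback, setting out from 31 and returning at 32: the formyl carbons are introduced by halogen–lithium exchange. NBS (2 equiv, CH2Cl2, −78 °C) would give the ring-A dibromide F7, and MOMCl with i-Pr2NEt the bis(methoxymethyl) ether F8. t-BuLi (THF, −78 °C) followed by DMF would give the protected dialdehyde F9, and HCl in MeOH would remove both methoxymethyl groups to give 32.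

Further compounds
F1 | step 14 | silyl-protected cyclopentanone from hydride trapping (H on C-9, centre undefined) | CC[Si](CC)(CC)Oc1cc(OCc2ccccc2)cc(OCc2ccccc2)c1C[C@@]1(C)CC(=O)C2[C@@H]1[C@H]1[C@@H](C[C@@H]2C)C1(C)C
F2 | step 14 | C-9=C-10 trimethylsilyl enol ether of F1 | CC[Si](CC)(CC)Oc1cc(OCc2ccccc2)cc(OCc2ccccc2)c1C[C@@]1(C)CC(O[Si](C)(C)C)=C2[C@@H]1[C@H]1[C@@H](C[C@@H]2C)C1(C)C
F3 | step 14 | C-9 bromo ketone (C-9 undefined) | CC[Si](CC)(CC)Oc1cc(OCc2ccccc2)cc(OCc2ccccc2)c1C[C@@]1(C)CC(=O)C2(Br)[C@@H]1[C@H]1[C@@H](C[C@@H]2C)C1(C)C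
F4 | step 19 | C-1 aryl ketone of 28 | O=C1c2c(OCc4ccccc4)cc(OCc4ccccc4)cc2O[C@]23CC[C@@]1(C)[C@H]2[C@H]1[C@@H](C[C@@H]3C)C1(C)C
F5 | step 19 | C-1 isobutyl tertiary alcohol (C-1 undefined) | CC(C)CC1(O)c2c(OCc4ccccc4)cc(OCc4ccccc4)cc2O[C@]23CC[C@@]1(C)[C@H]2[C@H]1[C@@H](C[C@@H]3C)C1(C)C
F6 | step 19 | C-1 isobutyl pentacycle, dibenzyl ether | CC(C)C[C@H]1c2c(OCc4ccccc4)cc(OCc4ccccc4)cc2O[C@]23CC[C@@]1(C)[C@H]2[C@H]1[C@@H](C[C@@H]3C)C1(C)C
F7 | step 21 | ring-A dibromide of 31 | CC(C)C[C@H]1c2c(O)c(Br)c(O)c(Br)c2O[C@]23CC[C@@]1(C)[C@H]2[C@H]1[C@@H](C[C@@H]3C)C1(C)C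
F8 | step 21 | bis(methoxymethyl) ether of F7 | CC(C)C[C@H]1c2c(OCOC)c(Br)c(OCOC)c(Br)c2O[C@]23CC[C@@]1(C)[C@H]2[C@H]1[C@@H](C[C@@H]3C)C1(C)C
F9 | step 21 | bis(methoxymethyl) ether of 32 | CC(C)C[C@H]1c2c(OCOC)c(C=O)c(OCOC)c(C=O)c2O[C@]23CC[C@@]1(C)[C@H]2[C@H]1[C@@H](C[C@@H]3C)C1(C)C
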